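**Retrosynthetic overview**

1. Target ⇐ Pinnick oxidation of the C12 enal ⇐ acetal and silyl ether hydrolysis ⇐ site-selective acylation of the C8 hydroxyl of a 6,8-diol with (Z)-4-acetoxy-2-methylbut-2-enoic acid, itself from 3-methylfuran-2(5H)-one (elemane numbering for ring carbons).
2. The 6,8-diol ⇐ axial-selective reduction of the C6 ketone ⇐ one-flask vicinal dialkenylation of a 2-iodo-3-methylcyclohexenone: C10–vinyl by 1,4-addition trans to the C8 silyloxy group, C5–C4 by Negishi coupling of the iodo enol silane, C5–H by face-selective protonation.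
3. The iodoenone ⇐ α-iodination, β-methylation and two dehydrogenations of a 2-alkenyl-3-silyloxycyclohexanone.
4. That ketone ⇐ semipinacol 1,2-alkenyl shift (C6 → C7) in a 2,3-epoxy tertiary alcohol ⇐ α-lithioacrolein acetal + (2S,3S)-2,3-epoxycyclohexanone ⇐ asymmetric epoxidation of cyclohex-2-en-1-one.
5. Rings: the only carbocycle is bought as cyclohexenone; the oxirane is the sole ring formed (step 3) and is consumed in the 1,2-shift (step 5).

Assumption: the target is the stereoisomer written in the SMILES (ring carbons 5R,6S,7S,8S,10R; Z ester), and the four numbered starting materials are catalogue compounds.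

**Route**

Step 1
Reactants: 1 2-bromoprop-2-en-1-ol
Product: 2 tert-butyl[(2-bromoprop-2-en-1-yl)oxy]dimethylsilane
Conditions: TBSCl, imidazole, CH2Cl2, 0 → 23 °C
Reagents that add atoms: tert-butyl(chloro)dimethylsilane, CC(C)(C)[Si](C)(C)Cl
Why: Standard imidazole-promoted O-silylation of a primary allylic alcohol (Corey silyl ether formation); no stereocentre is involved.

Step 2
Reactants: 3 3-methylfuran-2(5H)-one
Product: 6 (2Z)-4-(acetyloxy)-2-methylbut-2-enoic acid, via sodium hydroxy-enoate 4 (not isolated), via disodium alkoxide-carboxylate 5 (not isolated)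
Conditions: NaOH (1.0 equiv), H2O, 23 °C, freeze-dry; NaH (1.05 equiv), THF/DMF, 0 °C; Ac2O (1.05 equiv), −20 °C; cold 1 M HCl to pH 3
Reagents that add atoms: sodium hydroxide, [Na+].[OH-]; acetic anhydride, CC(=O)OC(C)=O
Why: Lactone saponification keeps the ring-imposed Z double bond, and O-acetylation of the far more nucleophilic alkoxide of the dianion never activates the carboxylate, so the Z acid is obtained on cold acidification without relactonisation (ester hydrolysis, alkoxide acylation).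

Step 3
Reactants: 7 cyclohex-2-en-1-one
Product: 8 (1S,6S)-7-oxabicyclo[4.1.0]heptan-2-one
Conditions: 9-amino-9-deoxy-epi-quinine·2 CF3CO2H (10 mol%; or its quinidine-derived pseudo-enantiomer, whichever gives the 2S,3S oxide), 50% aq. H2O2, dioxane, 50 °C
Reagents that add atoms: hydrogen peroxide, OO
Why: Iminium-activated asymmetric Weitz–Scheffer epoxidation of a cyclic enone, in which the chiral primary ammonium salt steers hydroperoxide addition to one enone face, fixes both oxirane stereocentres and with them the absolute configuration of the whole route.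

Step 4
Reactants: 8 (1S,6S)-7-oxabicyclo[4.1.0]heptan-2-one; 9 2-bromo-3,3-dimethoxyprop-1-ene
Product: 11 (1S,2S,6S)-2-(3,3-dimethoxyprop-1-en-2-yl)-7-oxabicyclo[4.1.0]heptan-2-ol, via alkenyllithium 10 (not isolated)
Conditions: 9, t-BuLi (2 equiv), Et2O, −78 °C; then 8, −78 °C; H2O quench
Reagents that add atoms: none
Why: Bromine–lithium exchange gives the α-lithiated acrolein acetal, which adds 1,2 to the ketone from the face opposite the oxirane oxygen (the usual anti attack on 2,3-epoxycyclohexanones), so the alkenyl group ends up anti and the hydroxyl syn to the epoxide, as the shift requires.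

Step 5
Reactants: 11 (1S,2S,6S)-2-(3,3-dimethoxyprop-1-en-2-yl)-7-oxabicyclo[4.1.0]heptan-2-ol
Product: 13 (2R,3S)-2-(3,3-dimethoxyprop-1-en-2-yl)-3-[(triethylsilyl)oxy]cyclohexan-1-one, via epoxy silyl ether 12 (not isolated)
Conditions: TESOTf (1.3 equiv), 2,6-lutidine (1.1 equiv), CH2Cl2, −78 → −30 °C
Reagents that add atoms: triethylsilyl trifluoromethanesulfonate, CC[Si](CC)(CC)OS(=O)(=O)C(F)(F)F
Why: Key step, a semipinacol rearrangement of a 2,3-epoxy alcohol silyl ether (Suzuki–Tsuchihashi type): after O-silylation the excess silyl triflate activates the oxirane and the alkenyl group undergoes a stereospecific 1,2-shift anti to the breaking C–O bond, so C2 is formed with inversion, trans to the retained silyloxy centre C3, and the ketone is unveiled.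

Step 6
Reactants: 13 (2R,3S)-2-(3,3-dimethoxyprop-1-en-2-yl)-3-[(triethylsilyl)oxy]cyclohexan-1-one
Product: 15 (5S,6R)-6-(3,3-dimethoxyprop-1-en-2-yl)-5-[(triethylsilyl)oxy]cyclohex-2-en-1-one, via trimethylsilyl enol ether 14 (not isolated)
Conditions: LiN(i-Pr)2, TMSCl (in situ), THF, −78 °C; then Pd(OAc)2 (10 mol%), O2 (1 atm), DMSO, 23 °C
Reagents that add atoms: none
Why: Kinetic deprotonation with in situ silylation takes the unhindered methylene instead of the substituted α-methine, and Saegusa–Ito oxidation of the enol silane by divalent palladium under O2 gives the enone without touching the two stereocentres.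

Step 7
Reactants: 15 (5S,6R)-6-(3,3-dimethoxyprop-1-en-2-yl)-5-[(triethylsilyl)oxy]cyclohex-2-en-1-one
Product: 17 (5S,6R)-6-(3,3-dimethoxyprop-1-en-2-yl)-3-methyl-5-[(triethylsilyl)oxy]cyclohex-2-en-1-one, via methylated enol silane 16 (not isolated)
Conditions: Me2CuLi, TMSCl, Et2O, −78 °C; then Pd(OAc)2 (10 mol%), O2 (1 atm), DMSO, 40 °C
Reagents that add atoms: lithium dimethylcuprate, [Li+].C[Cu-]C
Why: Gilman-cuprate 1,4-addition with silyl trapping followed by a second Saegusa–Ito oxidation of the regiodefined enol silane installs the β-methyl group and regenerates the enone, erasing the transient methyl-bearing stereocentre.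

Step 8
Reactants: 17 (5S,6R)-6-(3,3-dimethoxyprop-1-en-2-yl)-3-methyl-5-[(triethylsilyl)oxy]cyclohex-2-en-1-one
Product: 18 (5S,6R)-6-(3,3-dimethoxyprop-1-en-2-yl)-2-iodo-3-methyl-5-[(triethylsilyl)oxy]cyclohex-2-en-1-one
Conditions: I2 (2 equiv), pyridine/CH2Cl2 (1:1), 23 °C
Reagents that add atoms: iodine, II
Why: Johnson α-iodination of an enone under weakly basic conditions gives the 2-iodoenone needed for the next step; no stereocentre changes.

Step 9
Reactants: 18 (5S,6R)-6-(3,3-dimethoxyprop-1-en-2-yl)-2-iodo-3-methyl-5-[(triethylsilyl)oxy]cyclohex-2-en-1-one; 2 tert-butyl[(2-bromoprop-2-en-1-yl)oxy]dimethylsilane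
Product: 23 (2R,3R,5S,6R)-2-{3-[(tert-butyldimethylsilyl)oxy]prop-1-en-2-yl}-6-(3,3-dimethoxyprop-1-en-2-yl)-3-ethenyl-5-hydroxy-3-methylcyclohexan-1-one, via iodo enol silane 19 (not isolated), via alkenyllithium 20 (not isolated), via alkenylzinc chloride 21 (not isolated), via dienol silane 22 (not isolated)
Conditions: CH2=CHMgBr (1.2 equiv), CuBr·SMe2 (10 mol%), TMSCl (2 equiv), THF, −78 °C; then 21 [from 2: t-BuLi (2 equiv), Et2O, −78 °C; ZnCl2], Pd(P(t-Bu)3)2 (5 mol%), 23 °C; then HF·pyridine, pyridine, THF, −20 → 0 °C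
Reagents that add atoms: vinylmagnesium bromide, C=C[Mg]Br
Why: Proposed new method: a one-flask vicinal dialkenylation of an α-iodoenone, in which the iodine lowers the enone LUMO so that the TMSCl-accelerated, monovalent-copper-catalysed 1,4-addition of the vinyl Grignard (axial attack trans to the 5-silyloxy group, as for cuprate additions to 5-silyloxycyclohexenones) outruns attack at the C–I bond at −78 °C and is trapped as the 2-iodo silyl enol ether 19, a vinyl iodide that zerovalent palladium inserts into for Negishi coupling with 21, after which fluoride frees the dienolate and it is protonated at the α-carbon from the face opposite the now axial vinyl group (setting C2 cis to vinyl) while the triethylsilyl ether is cleaved; the closest known reactions are cuprate conjugate addition with enolate trapping and Negishi coupling of α-iodoenones and α-halo enol ethers.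

Step 10
Reactants: 23 (2R,3R,5S,6R)-2-{3-[(tert-butyldimethylsilyl)oxy]prop-1-en-2-yl}-6-(3,3-dimethoxyprop-1-en-2-yl)-3-ethenyl-5-hydroxy-3-methylcyclohexan-1-one
Product: 24 (1S,2R,3S,4R,5R)-4-{3-[(tert-butyldimethylsilyl)oxy]prop-1-en-2-yl}-2-(3,3-dimethoxyprop-1-en-2-yl)-5-ethenyl-5-methylcyclohexane-1,3-diol
Conditions: LiBH(s-Bu)3 (3 equiv), THF, −78 → −40 °C; H2O quench
Reagents that add atoms: none
Why: The bulky trialkylborohydride attacks the ketone along the equatorial trajectory, from the face opposite the axial vinyl group, giving the axial alcohol cis to both flanking alkenyl groups (steric-approach-controlled reduction).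

Step 11
Reactants: 24 (1S,2R,3S,4R,5R)-4-{3-[(tert-butyldimethylsilyl)oxy]prop-1-en-2-yl}-2-(3,3-dimethoxyprop-1-en-2-yl)-5-ethenyl-5-methylcyclohexane-1,3-diol; 6 (2Z)-4-(acetyloxy)-2-methylbut-2-enoic acid
Product: 26 (1S,2S,3S,4R,5R)-4-{3-[(tert-butyldimethylsilyl)oxy]prop-1-en-2-yl}-2-(3,3-dimethoxyprop-1-en-2-yl)-5-ethenyl-3-hydroxy-5-methylcyclohexyl (2Z)-4-(acetyloxy)-2-methylbut-2-enoate, via mixed anhydride 25 (not isolated)
Conditions: 6, 2,4,6-Cl3C6H2COCl, Et3N, toluene, 23 °C; then 24, 75 °C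
Reagents that add atoms: none
Why: Yamaguchi esterification through the mixed anhydride without a nucleophilic catalyst keeps the Z-enoate geometry, and acylation is site-selective for the equatorial hydroxyl because the other one is axial and flanked by two branched carbons.

Step 12
Reactants: 26 (1S,2S,3S,4R,5R)-4-{3-[(tert-butyldimethylsilyl)oxy]prop-1-en-2-yl}-2-(3,3-dimethoxyprop-1-en-2-yl)-5-ethenyl-3-hydroxy-5-methylcyclohexyl (2Z)-4-(acetyloxy)-2-methylbut-2-enoate
Product: 27 (1S,2S,3S,4R,5R)-5-ethenyl-3-hydroxy-4-(3-hydroxyprop-1-en-2-yl)-5-methyl-2-(3-oxoprop-1-en-2-yl)cyclohexyl (2Z)-4-(acetyloxy)-2-methylbut-2-enoate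
Conditions: 48% aq. HF/MeCN (1:19), 0 → 23 °C
Reagents that add atoms: water, O
Why: Aqueous HF cleaves the primary silyl ether and hydrolyses the dimethyl acetal of the enal in one operation (fluoride desilylation, acid-catalysed acetal hydrolysis) while both esters and all stereocentres are untouched.

Step 13
Reactants: 27 (1S,2S,3S,4R,5R)-5-ethenyl-3-hydroxy-4-(3-hydroxyprop-1-en-2-yl)-5-methyl-2-(3-oxoprop-1-en-2-yl)cyclohexyl (2Z)-4-(acetyloxy)-2-methylbut-2-enoate
Product: 28 2-[(1S,2S,3R,4R,6S)-6-{[(2Z)-4-(acetyloxy)-2-methylbut-2-enoyl]oxy}-4-ethenyl-2-hydroxy-3-(3-hydroxyprop-1-en-2-yl)-4-methylcyclohexyl]prop-2-enoic acid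
Conditions: NaClO2, NaH2PO4, 2-methylbut-2-ene, t-BuOH/H2O, 0 °C
Reagents that add atoms: sodium chlorite, [Na+].[O-]Cl=O
Why: Pinnick oxidation of the α-substituted acrolein to the acrylic acid under phosphate buffer with a hypochlorite scavenger tolerates the free hydroxyls, the alkenes and both esters and avoids the acid that would lactonise the product.

**Compound list**

1 | 2-bromoprop-2-en-1-ol | OCC(Br)=C | starting material
2 | tert-butyl[(2-bromoprop-2-en-1-yl)oxy]dimethylsilane | C=C(Br)CO[Si](C)(C)C(C)(C)C | intermediate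
3 | 3-methylfuran-2(5H)-one | CC1=CCOC1=O | starting material
4 | sodium (2Z)-4-hydroxy-2-methylbut-2-enoate | [Na+].[O-]C(=O)/C(C)=C\CO | intermediate
5 | disodium (2Z)-2-methyl-4-oxidobut-2-enoate | [Na+].[Na+].[O-]C(=O)/C(C)=C\C[O-] | intermediate
6 | (2Z)-4-(acetyloxy)-2-methylbut-2-enoic acid | OC(=O)/C(C)=C\COC(C)=O | intermediate
7 | cyclohex-2-en-1-one | O=C1C=CCCC1 | starting material
8 | (1S,6S)-7-oxabicyclo[4.1.0]heptan-2-one | O=C1CCC[C@@H]2O[C@H]12 | intermediate
9 | 2-bromo-3,3-dimethoxyprop-1-ene | C=C(Br)C(OC)OC | starting material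
10 | (3,3-dimethoxyprop-1-en-2-yl)lithium | [Li]C(=C)C(OC)OC | intermediate
11 | (1S,2S,6S)-2-(3,3-dimethoxyprop-1-en-2-yl)-7-oxabicyclo[4.1.0]heptan-2-ol | O[C@]1(C(=C)C(OC)OC)CCC[C@@H]2O[C@H]12 | intermediate
12 | {[(1S,2S,6S)-2-(3,3-dimethoxyprop-1-en-2-yl)-7-oxabicyclo[4.1.0]heptan-2-yl]oxy}triethylsilane | CC[Si](CC)(CC)O[C@]1(C(=C)C(OC)OC)CCC[C@@H]2O[C@H]12 | intermediate
13 | (2R,3S)-2-(3,3-dimethoxyprop-1-en-2-yl)-3-[(triethylsilyl)oxy]cyclohexan-1-one | O=C1CCC[C@H](O[Si](CC)(CC)CC)[C@H]1C(=C)C(OC)OC | intermediate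
14 | {[(5S,6R)-6-(3,3-dimethoxyprop-1-en-2-yl)-5-[(triethylsilyl)oxy]cyclohex-1-en-1-yl]oxy}trimethylsilane | C[Si](C)(C)OC1=CCC[C@H](O[Si](CC)(CC)CC)[C@H]1C(=C)C(OC)OC | intermediate
15 | (5S,6R)-6-(3,3-dimethoxyprop-1-en-2-yl)-5-[(triethylsilyl)oxy]cyclohex-2-en-1-one | O=C1C=CC[C@H](O[Si](CC)(CC)CC)[C@H]1C(=C)C(OC)OC | intermediate
16 | {[(3S,5S,6R)-6-(3,3-dimethoxyprop-1-en-2-yl)-3-methyl-5-[(triethylsilyl)oxy]cyclohex-1-en-1-yl]oxy}trimethylsilane | C[Si](C)(C)OC1=C[C@@H](C)C[C@H](O[Si](CC)(CC)CC)[C@H]1C(=C)C(OC)OC | intermediate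
17 | (5S,6R)-6-(3,3-dimethoxyprop-1-en-2-yl)-3-methyl-5-[(triethylsilyl)oxy]cyclohex-2-en-1-one | O=C1C=C(C)C[C@H](O[Si](CC)(CC)CC)[C@H]1C(=C)C(OC)OC | intermediate
18 | (5S,6R)-6-(3,3-dimethoxyprop-1-en-2-yl)-2-iodo-3-methyl-5-[(triethylsilyl)oxy]cyclohex-2-en-1-one | O=C1C(I)=C(C)C[C@H](O[Si](CC)(CC)CC)[C@H]1C(=C)C(OC)OC | intermediate
19 | {[(3R,5S,6R)-6-(3,3-dimethoxyprop-1-en-2-yl)-3-ethenyl-2-iodo-3-methyl-5-[(triethylsilyl)oxy]cyclohex-1-en-1-yl]oxy}trimethylsilane | C[Si](C)(C)OC1=C(I)[C@@](C)(C=C)C[C@H](O[Si](CC)(CC)CC)[C@H]1C(=C)C(OC)OC | intermediate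
20 | {3-[(tert-butyldimethylsilyl)oxy]prop-1-en-2-yl}lithium | [Li]C(=C)CO[Si](C)(C)C(C)(C)C | intermediate
21 | chloro{3-[(tert-butyldimethylsilyl)oxy]prop-1-en-2-yl}zinc | Cl[Zn]C(=C)CO[Si](C)(C)C(C)(C)C | intermediate
22 | {[(3R,5S,6R)-2-{3-[(tert-butyldimethylsilyl)oxy]prop-1-en-2-yl}-6-(3,3-dimethoxyprop-1-en-2-yl)-3-ethenyl-3-methyl-5-[(triethylsilyl)oxy]cyclohex-1-en-1-yl]oxy}trimethylsilane | C[Si](C)(C)OC1=C(C(=C)CO[Si](C)(C)C(C)(C)C)[C@@](C)(C=C)C[C@H](O[Si](CC)(CC)CC)[C@H]1C(=C)C(OC)OC | intermediate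
23 | (2R,3R,5S,6R)-2-{3-[(tert-butyldimethylsilyl)oxy]prop-1-en-2-yl}-6-(3,3-dimethoxyprop-1-en-2-yl)-3-ethenyl-5-hydroxy-3-methylcyclohexan-1-one | O=C1[C@@H](C(=C)CO[Si](C)(C)C(C)(C)C)[C@@](C)(C=C)C[C@H](O)[C@H]1C(=C)C(OC)OC | intermediate
24 | (1S,2R,3S,4R,5R)-4-{3-[(tert-butyldimethylsilyl)oxy]prop-1-en-2-yl}-2-(3,3-dimethoxyprop-1-en-2-yl)-5-ethenyl-5-methylcyclohexane-1,3-diol | O[C@H]1[C@@H](C(=C)CO[Si](C)(C)C(C)(C)C)[C@@](C)(C=C)C[C@H](O)[C@H]1C(=C)C(OC)OC | intermediate
25 | (2Z)-4-(acetyloxy)-2-methylbut-2-enoic 2,4,6-trichlorobenzoic anhydride | O=C(OC(=O)c1c(Cl)cc(Cl)cc1Cl)/C(C)=C\COC(C)=O | intermediate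
26 | (1S,2S,3S,4R,5R)-4-{3-[(tert-butyldimethylsilyl)oxy]prop-1-en-2-yl}-2-(3,3-dimethoxyprop-1-en-2-yl)-5-ethenyl-3-hydroxy-5-methylcyclohexyl (2Z)-4-(acetyloxy)-2-methylbut-2-enoate | O[C@H]1[C@@H](C(=C)CO[Si](C)(C)C(C)(C)C)[C@@](C)(C=C)C[C@H](OC(=O)/C(C)=C\COC(C)=O)[C@H]1C(=C)C(OC)OC | intermediate
27 | (1S,2S,3S,4R,5R)-5-ethenyl-3-hydroxy-4-(3-hydroxyprop-1-en-2-yl)-5-methyl-2-(3-oxoprop-1-en-2-yl)cyclohexyl (2Z)-4-(acetyloxy)-2-methylbut-2-enoate | O[C@H]1[C@@H](C(=C)CO)[C@@](C)(C=C)C[C@H](OC(=O)/C(C)=C\COC(C)=O)[C@H]1C(=C)C=O | intermediate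
28 | 2-[(1S,2S,3R,4R,6S)-6-{[(2Z)-4-(acetyloxy)-2-methylbut-2-enoyl]oxy}-4-ethenyl-2-hydroxy-3-(3-hydroxyprop-1-en-2-yl)-4-methylcyclohexyl]prop-2-enoic acid | C=C[C@@]1(C)C[C@H](OC(=O)/C(C)=C\COC(C)=O)[C@@H](C(=C)C(=O)O)[C@@H](O)[C@H]1C(=C)CO | target

**Step count and risks**

Total step count: 13 (two fragment steps and eleven in the main line). Longest linear sequence: 11 steps, from cyclohex-2-en-1-one (steps 3 to 13).

The three steps most likely to fail:

Step 5 (1,2-shift). The silyl triflate can ionise the dimethyl acetal, and ring contraction by migration of the ring methylene can compete with the inductively deactivated alkenyl group. The fallback sets out from 11 and no longer uses a silyl triflate: the free epoxy alcohol is rearranged as its zinc chelate (ZnBr2, 10 mol%, CH2Cl2, 0 °C; the known chelation-type semipinacol of tertiary α-hydroxy epoxides) to the aldol (2R,3S)-2-(3,3-dimethoxyprop-1-en-2-yl)-3-hydroxycyclohexan-1-one F1, which is silylated in a separate operation (TESCl, imidazole, DMF) and comes back to the route at 13.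

Step 6 (first dehydrogenation). Deprotonation at the α-methine instead of the methylene would expel the β-silyloxy group. The fallback sets out from 8, where only one side of the ketone can enolise, and installs the unsaturation handle before the ketone becomes doubly enolisable:
- Sulfenylation of 8 (LiN(i-Pr)2, THF, −78 °C; PhSSO2Ph) gives (1S,6S)-3-(phenylsulfanyl)-7-oxabicyclo[4.1.0]heptan-2-one F2.
- Addition of alkenyllithium 10 (Et2O, −78 °C) gives (1S,2S,6S)-2-(3,3-dimethoxyprop-1-en-2-yl)-3-(phenylsulfanyl)-7-oxabicyclo[4.1.0]heptan-2-ol F3.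
- TESOTf/2,6-lutidine converts F3 through {[(1S,2S,6S)-2-(3,3-dimethoxyprop-1-en-2-yl)-3-(phenylsulfanyl)-7-oxabicyclo[4.1.0]heptan-2-yl]oxy}triethylsilane F4 into (2R,3S)-2-(3,3-dimethoxyprop-1-en-2-yl)-6-(phenylsulfanyl)-3-[(triethylsilyl)oxy]cyclohexan-1-one F5.
- Oxidation (mCPBA, CH2Cl2, −78 °C) gives (2R,3S)-6-(benzenesulfinyl)-2-(3,3-dimethoxyprop-1-en-2-yl)-3-[(triethylsilyl)oxy]cyclohexan-1-one F6.
- Thermal syn-elimination of F6 (toluene, 90 °C), which can only run toward the methylene, comes back to the route at 15.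

Step 9 (proposed new one-flask dialkenylation). The cuprate may attack the C–I bond instead of adding 1,4, or the α-iodo enolate may lose iodide before silylation. The fallback uses known chemistry, sets out from 18 and inverts the order of the two bond formations. Negishi coupling of 18 with the zinc reagent 21 (Pd(P(t-Bu)3)2, THF, 23 °C) gives the dienone (5S,6R)-2-{3-[(tert-butyldimethylsilyl)oxy]prop-1-en-2-yl}-6-(3,3-dimethoxyprop-1-en-2-yl)-3-methyl-5-[(triethylsilyl)oxy]cyclohex-2-en-1-one F7. Copper-catalysed 1,4-addition of CH2=CHMgBr with TMSCl to F7 (the known cuprate addition to 2,3-disubstituted cyclohexenones, again trans to the silyloxy group) comes back to the route at the dienol silane 22, which is taken on to 23 with HF·pyridine as in step 9.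

Further compounds

F1 | step 5 | (2R,3S)-2-(3,3-dimethoxyprop-1-en-2-yl)-3-hydroxycyclohexan-1-one | O=C1CCC[C@H](O)[C@H]1C(=C)C(OC)OC
F2 | step 6 | (1S,6S)-3-(phenylsulfanyl)-7-oxabicyclo[4.1.0]heptan-2-one | O=C1C(Sc2ccccc2)CC[C@@H]3O[C@H]13
F3 | step 6 | (1S,2S,6S)-2-(3,3-dimethoxyprop-1-en-2-yl)-3-(phenylsulfanyl)-7-oxabicyclo[4.1.0]heptan-2-ol | O[C@]1(C(=C)C(OC)OC)C(Sc2ccccc2)CC[C@@H]3O[C@H]13
F4 | step 6 | {[(1S,2S,6S)-2-(3,3-dimethoxyprop-1-en-2-yl)-3-(phenylsulfanyl)-7-oxabicyclo[4.1.0]heptan-2-yl]oxy}triethylsilane | CC[Si](CC)(CC)O[C@]1(C(=C)C(OC)OC)C(Sc2ccccc2)CC[C@@H]3O[C@H]13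
F5 | step 6 | (2R,3S)-2-(3,3-dimethoxyprop-1-en-2-yl)-6-(phenylsulfanyl)-3-[(triethylsilyl)oxy]cyclohexan-1-one | O=C1C(Sc2ccccc2)CC[C@H](O[Si](CC)(CC)CC)[C@H]1C(=C)C(OC)OC
F6 | step 6 | (2R,3S)-6-(benzenesulfinyl)-2-(3,3-dimethoxyprop-1-en-2-yl)-3-[(triethylsilyl)oxy]cyclohexan-1-one | O=C1C(S(=O)c2ccccc2)CC[C@H](O[Si](CC)(CC)CC)[C@H]1C(=C)C(OC)OC
F7 | step 9 | (5S,6R)-2-{3-[(tert-butyldimethylsilyl)oxy]prop-1-en-2-yl}-6-(3,3-dimethoxyprop-1-en-2-yl)-3-methyl-5-[(triethylsilyl)oxy]cyclohex-2-en-1-one | O=C1C(C(=C)CO[Si](C)(C)C(C)(C)C)=C(C)C[C@H](O[Si](CC)(CC)CC)[C@H]1C(=C)C(OC)OC
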